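**Retrosynthetic overview**

- The target is (3R,5S,10R,13R)-3-bromolabda-8(9),14-dien-13-ol. Ring B (C5–C10) has its only alkene at C8=C9, between the ring-fusion atoms C5 and C10, so it is the cyclohexene of a [4+2] between a C7=C8–C9=C10 diene and a C5=C6 dienophile tethered through C1–C4.
- Endgame: the C3 bromide comes from a C3 ketone (bulky hydride to the axial alcohol, then bromide with inversion), and the C6 formyl group that activated the dienophile is removed by oxidation and radical decarboxylation.
- Key disconnection: C5–C10 and C6–C7 lead back to the acyclic (2E,8E)-2,8,10-undecatrienal 23 (the tether length that gives decalins). Rings A and B form in the same step, B as the cycloaddition ring and A as the tether ring.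
- Trienal 23 comes from C1–C2 alkylation of the lithium enolate of methyl ketone 20 with dienyl bromide 14. Ketone 20 is made from prenyl chloride, a Weinreb amide and acrolein acetal, with cross-metathesis done while only one alkene is present.
- Bromide 14 comes from (R)-linalool (C9, C11–C16 and the C13 stereocentre) via aldehyde 4 and β-keto ester 8. An (E)-enol tosylate and a Suzuki coupling fix the C9=C10 geometry.

Key step: step 13

Assumptions: labdane numbering is used for ring and side-chain atoms; (R)-(−)-linalool of high enantiomeric purity supplies C13; the usual shielding model of the imidazolidinone is taken to hold for this enal, and if the sense were opposite the (2S,5S) catalyst would be used in step 13.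

**Route**

Step 1
Reactants: 1 (R)-linalool
Product: 2 (3R)-3,7-dimethyl-3-(triethylsilyloxy)octa-1,6-diene
Conditions: TESOTf, 2,6-lutidine, CH2Cl2, −78 → 0 °C
Reagents that add atoms: triethylsilyl trifluoromethanesulfonate, CC[Si](CC)(CC)OS(=O)(=O)C(F)(F)F
Why: Silylation of a tertiary alcohol with a silyl triflate and a hindered base should be clean and leaves the C13 stereocentre untouched.

Step 2
Reactants: 2 (3R)-3,7-dimethyl-3-(triethylsilyloxy)octa-1,6-diene
Product: 4 (4R)-4-methyl-4-(triethylsilyloxy)hex-5-enal, via linalyl epoxide 3 (not isolated)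
Conditions: mCPBA, NaHCO3, CH2Cl2, 0 °C; then H5IO6, THF/H2O, 0 °C
Reagents that add atoms: 3-chloroperbenzoic acid, OOC(=O)c1cccc(Cl)c1
Why: Prilezhaev epoxidation should pick the electron-rich trisubstituted alkene over the vinyl group, and periodic acid cleaves the epoxide through its diol to the aldehyde and acetone.

Step 3
Reactants: 4 (4R)-4-methyl-4-(triethylsilyloxy)hex-5-enal; 5 methyl propanoate
Product: 7 methyl (6R)-3-hydroxy-2,6-dimethyl-6-(triethylsilyloxy)oct-7-enoate (mixture at C2/C3), via lithium ester enolate 6 (not isolated)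
Conditions: LDA, THF, −78 °C; then 4; aq. NH4Cl
Reagents that add atoms: none
Why: Aldol addition of an ester lithium enolate to an unhindered aldehyde; the two new centres form as a mixture and are both erased in steps 4 and 5.

Step 4
Reactants: 7 methyl (6R)-3-hydroxy-2,6-dimethyl-6-(triethylsilyloxy)oct-7-enoate
Product: 8 methyl (6R)-2,6-dimethyl-3-oxo-6-(triethylsilyloxy)oct-7-enoate
Conditions: Dess–Martin periodinane, NaHCO3, CH2Cl2, 0 °C → rt
Reagents that add atoms: none
Why: Dess–Martin oxidation of the secondary alcohol under buffered conditions should give the α-methyl β-keto ester without touching the silyl ether or the vinyl group.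

Step 5
Reactants: 8 methyl (6R)-2,6-dimethyl-3-oxo-6-(triethylsilyloxy)oct-7-enoate
Product: 9 methyl (2E,6R)-2,6-dimethyl-3-(tosyloxy)-6-(triethylsilyloxy)octa-2,7-dienoate
Conditions: TsCl, Me2N(CH2)6NMe2, MeCN, 0 °C
Reagents that add atoms: 4-toluenesulfonyl chloride, Cc1ccc(cc1)S(Cl)(=O)=O
Why: Amine-mediated enol tosylation of an α-substituted β-keto ester in the absence of a chelating metal should sulfonylate the open enolate and give the E isomer (TsO trans to the ester), whereas lithium-containing conditions would give Z.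

Step 6
Reactants: 9 methyl (2E,6R)-2,6-dimethyl-3-(tosyloxy)-6-(triethylsilyloxy)octa-2,7-dienoate; 10 isopropenylboronic acid pinacol ester
Product: 11 methyl (2E,6R)-2,6-dimethyl-3-(prop-1-en-2-yl)-6-(triethylsilyloxy)octa-2,7-dienoate
Conditions: Pd(OAc)2 (5 mol%), SPhos (10 mol%), K3PO4, THF/H2O, 60 °C
Reagents that add atoms: none
Why: Suzuki–Miyaura coupling of an activated β-tosyloxy acrylate proceeds with retention at the alkene, so the isopropenyl group (C8) should end trans to the ester carbon (C1) and cis to the C10 methyl.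

Step 7
Reactants: 11 methyl (2E,6R)-2,6-dimethyl-3-(prop-1-en-2-yl)-6-(triethylsilyloxy)octa-2,7-dienoate
Product: 12 (2E,6R)-2,6-dimethyl-3-(prop-1-en-2-yl)-6-(triethylsilyloxy)octa-2,7-dien-1-ol
Conditions: DIBAL-H (2.5 equiv), CH2Cl2, −78 °C; Rochelle salt
Reagents that add atoms: none
Why: DIBAL-H reduces the hindered dienoate by 1,2-addition to the allylic alcohol without changing the alkene geometry.

Step 8
Reactants: 12 (2E,6R)-2,6-dimethyl-3-(prop-1-en-2-yl)-6-(triethylsilyloxy)octa-2,7-dien-1-ol
Product: 14 (2E,6R)-1-bromo-2,6-dimethyl-3-(prop-1-en-2-yl)-6-(triethylsilyloxy)octa-2,7-diene, via allylic mesylate 13 (not isolated)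
Conditions: MsCl, Et3N, CH2Cl2, −40 °C; then LiBr, THF, −40 → 0 °C; used at once
Reagents that add atoms: lithium bromide, [Li+].[Br-]
Why: Mesylation followed by SN2 displacement with bromide at the primary allylic carbon avoids acid, so the alkene geometry and the tertiary silyl ether should survive.

Step 9
Reactants: 15 prenyl chloride; 16 N-methoxy-N-methylacetamide
Product: 18 3,3-dimethylpent-4-en-2-one, via prenylmagnesium chloride 17 (not isolated)
Conditions: Mg, THF, 0 °C; then 16, −78 → 0 °C; aq. NH4Cl
Reagents that add atoms: none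
Why: The prenyl Grignard reagent adds through its γ-carbon (SE2′, cyclic transition state) to create the C4 gem-dimethyl carbon, and the chelated tetrahedral adduct of the Weinreb amide stops the reaction at the ketone.

Step 10
Reactants: 18 3,3-dimethylpent-4-en-2-one; 19 acrolein diethyl acetal
Product: 20 (4E)-6,6-diethoxy-3,3-dimethylhex-4-en-2-one
Conditions: Hoveyda–Grubbs II (5 mol%), 19 (3 equiv), CH2Cl2, 40 °C
Reagents that add atoms: none
Why: Olefin cross-metathesis of a quaternary-allylic vinyl group (no homodimerisation) with an excess of the acetal partner should give the E alkene; it is done here because later intermediates carry a second vinyl group (C14=C15) of the same reactivity class.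

Step 11
Reactants: 20 (4E)-6,6-diethoxy-3,3-dimethylhex-4-en-2-one; 14 (2E,6R)-1-bromo-2,6-dimethyl-3-(prop-1-en-2-yl)-6-(triethylsilyloxy)octa-2,7-diene
Product: 22 (2E,8E)-1,1-diethoxy-4,4,8,10-tetramethyl-9-[(3R)-3-methyl-3-(triethylsilyloxy)pent-4-en-1-yl]undeca-2,8,10-trien-5-one, via lithium enolate 21 (not isolated)
Conditions: LDA, THF, −78 °C; then 14, DMPU, −78 → −20 °C
Reagents that add atoms: none
Why: Ketone 20 has a single enolisable position (C4 is quaternary), so its lithium enolate forms regiospecifically and SN2 alkylation at the primary allylic bromide forms the C1–C2 bond.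

Step 12
Reactants: 22 (2E,8E)-1,1-diethoxy-4,4,8,10-tetramethyl-9-[(3R)-3-methyl-3-(triethylsilyloxy)pent-4-en-1-yl]undeca-2,8,10-trien-5-one
Product: 23 (2E,8E)-4,4,8,10-tetramethyl-9-[(3R)-3-methyl-3-(triethylsilyloxy)pent-4-en-1-yl]-5-oxoundeca-2,8,10-trienal
Conditions: PPTS (cat.), acetone/H2O, rt
Reagents that add atoms: water, O
Why: An α,β-unsaturated acetal hydrolyses under weakly acidic conditions that the tertiary triethylsilyl ether and the diene should tolerate.

Step 13
Reactants: 23 (2E,8E)-4,4,8,10-tetramethyl-9-[(3R)-3-methyl-3-(triethylsilyloxy)pent-4-en-1-yl]-5-oxoundeca-2,8,10-trienal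
Product: 24 (5S,6R,10R,13R)-3-oxo-13-(triethylsilyloxy)labda-8(9),14-diene-6-carbaldehyde (trans-fused 6-formyl-3-oxo decalin)
Conditions: (2R,5R)-5-benzyl-2-tert-butyl-3-methylimidazolidin-4-one·TFA (20 mol%), MeCN/H2O (98:2), 0 °C → rt
Reagents that add atoms: none
Why: The imidazolidinone condenses with the unhindered enal of 23 (the C3 ketone, flanked by a quaternary carbon, should be left alone) to give an E iminium ion whose lowered LUMO adds to the tetra-alkyl diene C7=C8–C9=C10 in a concerted, asynchronous, suprafacial [4+2] that forms C5–C10 and C6–C7, after which hydrolysis releases 24 and the amine. The closest known reaction type is the imidazolidinone-catalysed enantioselective type 1 intramolecular Diels–Alder reaction of (E,E,E)-2,8,10-undecatrienals to trans-fused decalins, here asked to accept a fully substituted diene and to create a quaternary C10. Ring B (C5–C6–C7–C8–C9–C10) closes as the cycloaddition ring itself, and ring A (C1–C2–C3–C4–C5–C10) closes in the same event as the six-membered ring spanned by the four-atom tether C1–C4 between diene terminus C10 and dienophile carbon C5. The relative configuration of C5 and C10 comes from the endo transition state and the two E alkenes (tether outside and methyl inside on C10, iminium endo and C4 exo on the dienophile), which gives the trans ring fusion, and C6 follows from the E enal and is removed later. The absolute configuration at C5 and C10 is set by the catalyst, whose benzyl arm shields one face of the iminium so that, by the usual model, the (2R,5R) enantiomer should deliver 5S,10R, while the remote C13 centre plays no part. The step needs endo and π-facial selectivity on a diene twisted by its inside methyl group, and it is helped by intramolecularity, by the C4 gem-dimethyl group and the sp2 C3 in the tether, and by the match of an electron-rich diene with a cationic dienophile.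

Step 14
Reactants: 24 (5S,6R,10R,13R)-3-oxo-13-(triethylsilyloxy)labda-8(9),14-diene-6-carbaldehyde
Product: 25 (5S,6R,10R,13R)-3-oxo-13-(triethylsilyloxy)labda-8(9),14-diene-6-carboxylic acid
Conditions: NaClO2, NaH2PO4, 2-methyl-2-butene (large excess), t-BuOH/H2O, 0 °C → rt
Reagents that add atoms: sodium chlorite, [Na+].[O-]Cl=O
Why: Pinnick oxidation converts the aldehyde to the acid, with the excess alkene scavenging hypochlorite so that the C8=C9 and vinyl alkenes should be spared.

Step 15
Reactants: 25 (5S,6R,10R,13R)-3-oxo-13-(triethylsilyloxy)labda-8(9),14-diene-6-carboxylic acid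
Product: 27 (5S,10R,13R)-13-(triethylsilyloxy)labda-8(9),14-dien-3-one, via Barton ester 26 (not isolated)
Conditions: 2-mercaptopyridine N-oxide, DCC, DMAP (cat.), CH2Cl2, 0 °C, dark; then t-BuSH, hν (tungsten lamp), rt
Reagents that add atoms: none
Why: Barton reductive decarboxylation; the secondary C6 radical should be quenched by the thiol faster than it can add reversibly to C8=C9, and no stereocentre remains at C6.

Step 16
Reactants: 27 (5S,10R,13R)-13-(triethylsilyloxy)labda-8(9),14-dien-3-one
Product: 28 (3S,5S,10R,13R)-13-(triethylsilyloxy)labda-8(9),14-dien-3-ol (axial C3 hydroxyl)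
Conditions: L-Selectride, THF, −78 °C; aq. NH4Cl
Reagents that add atoms: none
Why: A bulky trialkylborohydride attacks a 4,4-dimethyl-3-keto trans-decalin from the equatorial direction, which should place the new hydroxyl axial (cis to H5, anti to the C10 methyl).

Step 17
Reactants: 28 (3S,5S,10R,13R)-13-(triethylsilyloxy)labda-8(9),14-dien-3-ol
Product: 29 (3R,5S,10R,13R)-3-bromo-13-(triethylsilyloxy)labda-8(9),14-diene
Conditions: CBr4, PPh3, 2,6-di-tert-butylpyridine, CH2Cl2, 0 °C → rt
Reagents that add atoms: carbon tetrabromide, BrC(Br)(Br)Br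
Why: Appel bromination runs by SN2 attack of bromide on the alkoxyphosphonium ion; with the leaving group axial the bromide enters along the open equatorial path and should give the equatorial 3R bromide with inversion, as known for axial 2,2-dimethylcyclohexanols.

Step 18
Reactants: 29 (3R,5S,10R,13R)-3-bromo-13-(triethylsilyloxy)labda-8(9),14-diene
Product: 30 (3R,5S,10R,13R)-3-bromolabda-8(9),14-dien-13-ol (target)
Conditions: HF·pyridine, pyridine, THF, 0 °C → rt
Reagents that add atoms: none
Why: Buffered fluoride desilylation removes the triethylsilyl group without base, so the hindered secondary bromide and the tertiary allylic alcohol should be kept.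

**Compound list**

1 | (R)-linalool | C=C[C@](C)(O)CCC=C(C)C | starting material
2 | (3R)-3,7-dimethyl-3-(triethylsilyloxy)octa-1,6-diene | C=C[C@](C)(O[Si](CC)(CC)CC)CCC=C(C)C | intermediate
3 | (3R)-6,7-epoxy-3,7-dimethyl-3-(triethylsilyloxy)oct-1-ene, both C6 epimers | C=C[C@](C)(O[Si](CC)(CC)CC)CCC1OC1(C)C | intermediate (not isolated)
4 | (4R)-4-methyl-4-(triethylsilyloxy)hex-5-enal | C=C[C@](C)(O[Si](CC)(CC)CC)CCC=O | intermediate
5 | methyl propanoate | CCC(=O)OC | starting material
6 | lithium enolate of methyl propanoate | CC=C(OC)O[Li] | intermediate (not isolated)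
7 | methyl (6R)-3-hydroxy-2,6-dimethyl-6-(triethylsilyloxy)oct-7-enoate, mixture at C2/C3 | C=C[C@](C)(O[Si](CC)(CC)CC)CCC(O)C(C)C(=O)OC | intermediate
8 | methyl (6R)-2,6-dimethyl-3-oxo-6-(triethylsilyloxy)oct-7-enoate | C=C[C@](C)(O[Si](CC)(CC)CC)CCC(=O)C(C)C(=O)OC | intermediate
9 | methyl (2E,6R)-2,6-dimethyl-3-(tosyloxy)-6-(triethylsilyloxy)octa-2,7-dienoate | COC(=O)/C(C)=C(/OS(=O)(=O)c1ccc(C)cc1)CC[C@@](C)(O[Si](CC)(CC)CC)C=C | intermediate
10 | isopropenylboronic acid pinacol ester | CC(=C)B1OC(C)(C)C(C)(C)O1 | starting material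
11 | methyl (2E,6R)-2,6-dimethyl-3-(prop-1-en-2-yl)-6-(triethylsilyloxy)octa-2,7-dienoate | COC(=O)/C(C)=C(/C(C)=C)CC[C@@](C)(O[Si](CC)(CC)CC)C=C | intermediate
12 | (2E,6R)-2,6-dimethyl-3-(prop-1-en-2-yl)-6-(triethylsilyloxy)octa-2,7-dien-1-ol | OC/C(C)=C(/C(C)=C)CC[C@@](C)(O[Si](CC)(CC)CC)C=C | intermediate
13 | methanesulfonate of 12 | CS(=O)(=O)OC/C(C)=C(/C(C)=C)CC[C@@](C)(O[Si](CC)(CC)CC)C=C | intermediate (not isolated)
14 | (2E,6R)-1-bromo-2,6-dimethyl-3-(prop-1-en-2-yl)-6-(triethylsilyloxy)octa-2,7-diene | BrC/C(C)=C(/C(C)=C)CC[C@@](C)(O[Si](CC)(CC)CC)C=C | intermediate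
15 | prenyl chloride | CC(C)=CCCl | starting material
16 | N-methoxy-N-methylacetamide | CC(=O)N(C)OC | starting material
17 | prenylmagnesium chloride | CC(C)=CC[Mg]Cl | intermediate (not isolated)
18 | 3,3-dimethylpent-4-en-2-one | CC(=O)C(C)(C)C=C | intermediate
19 | acrolein diethyl acetal | C=CC(OCC)OCC | starting material
20 | (4E)-6,6-diethoxy-3,3-dimethylhex-4-en-2-one | CC(=O)C(C)(C)/C=C/C(OCC)OCC | intermediate
21 | lithium enolate of 20 | C=C(O[Li])C(C)(C)/C=C/C(OCC)OCC | intermediate (not isolated)
22 | (2E,8E)-1,1-diethoxy-4,4,8,10-tetramethyl-9-[(3R)-3-methyl-3-(triethylsilyloxy)pent-4-en-1-yl]undeca-2,8,10-trien-5-one | CCOC(OCC)/C=C/C(C)(C)C(=O)CC/C(C)=C(/C(C)=C)CC[C@@](C)(O[Si](CC)(CC)CC)C=C | intermediate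
23 | (2E,8E)-4,4,8,10-tetramethyl-9-[(3R)-3-methyl-3-(triethylsilyloxy)pent-4-en-1-yl]-5-oxoundeca-2,8,10-trienal | O=C/C=C/C(C)(C)C(=O)CC/C(C)=C(/C(C)=C)CC[C@@](C)(O[Si](CC)(CC)CC)C=C | intermediate
24 | (5S,6R,10R,13R)-3-oxo-13-(triethylsilyloxy)labda-8(9),14-diene-6-carbaldehyde | C=C[C@](C)(O[Si](CC)(CC)CC)CCC1=C(C)C[C@@H](C=O)[C@@H]2C(C)(C)C(=O)CC[C@@]12C | intermediate
25 | (5S,6R,10R,13R)-3-oxo-13-(triethylsilyloxy)labda-8(9),14-diene-6-carboxylic acid | C=C[C@](C)(O[Si](CC)(CC)CC)CCC1=C(C)C[C@@H](C(=O)O)[C@@H]2C(C)(C)C(=O)CC[C@@]12C | intermediate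
26 | 2-thioxopyridin-1(2H)-yl ester of 25 (Barton ester) | C=C[C@](C)(O[Si](CC)(CC)CC)CCC1=C(C)C[C@@H](C(=O)On3ccccc3=S)[C@@H]2C(C)(C)C(=O)CC[C@@]12C | intermediate (not isolated)
27 | (5S,10R,13R)-13-(triethylsilyloxy)labda-8(9),14-dien-3-one | C=C[C@](C)(O[Si](CC)(CC)CC)CCC1=C(C)CC[C@@H]2C(C)(C)C(=O)CC[C@@]12C | intermediate
28 | (3S,5S,10R,13R)-13-(triethylsilyloxy)labda-8(9),14-dien-3-ol | C=C[C@](C)(O[Si](CC)(CC)CC)CCC1=C(C)CC[C@@H]2C(C)(C)[C@@H](O)CC[C@@]12C | intermediate
29 | (3R,5S,10R,13R)-3-bromo-13-(triethylsilyloxy)labda-8(9),14-diene | C=C[C@](C)(O[Si](CC)(CC)CC)CCC1=C(C)CC[C@@H]2C(C)(C)[C@H](Br)CC[C@@]12C | intermediate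
30 | (3R,5S,10R,13R)-3-bromolabda-8(9),14-dien-13-ol | C=C[C@](C)(O)CCC1=C(C)CC[C@@H]2C(C)(C)[C@H](Br)CC[C@@]12C | target

Total step count: 18. Longest linear sequence: 16 steps (steps 1–8, then 11–18).

**Steps most likely to fail**

Step 13. The diene is twisted by the inside C10 methyl and its 2,3-substituents, so it may not reach a planar s-cis geometry against a catalyst-bound, γ-quaternary iminium. The cycloaddition may then stall, or an uncatalysed background at higher temperature may give both ring-fusion enantiomers, which are diastereomers because of C13. The fallback replaces catalyst control by an auxiliary and a Lewis acid on the same disconnection and sets out from 23. Pinnick oxidation of the enal gives the (2E,8E)-trienoic acid F1. Activation as the pivalic mixed anhydride and acylation of lithiated (R)-4-benzyloxazolidin-2-one (enantiomer chosen by the chelated s-cis model) gives the trienimide F2. Me2AlCl in CH2Cl2 at −30 °C should then promote the endo cycloaddition to the cycloadduct imide F3. LiOH/H2O2 cleaves the auxiliary and the route is rejoined at acid 25.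

Step 17. β-Elimination of the activated axial oxygen toward C2, or a 1,2-shift from C4 after ionisation, may outrun substitution at the neopentyl carbon. The fallback separates activation from displacement and sets out from 28. Tf2O and pyridine at −40 °C give the axial triflate F6, which is treated cold with tetrabutylammonium bromide in toluene, a soluble and weakly basic bromide source with no phosphonium species or HBr present. The route is rejoined at 29.

Step 5. The enolate may react in a partly chelated or equilibrating form and give the Z enol tosylate, which would carry the isopropenyl group to the wrong side of C9=C10. The fallback builds the tetrasubstituted alkene by syn-carbometalation instead and sets out from 4. Ohira–Bestmann homologation gives the terminal alkyne F4, and n-BuLi followed by methyl chloroformate gives the ynoate F5. Syn-carbocupration with an isopropenyl cuprate (isopropenylmagnesium bromide, CuBr·SMe2, THF, −78 °C) and trapping of the α-cuprio ester with MeI in the presence of HMPA at −78 °C should place the isopropenyl and methyl groups cis. The route is rejoined at 11.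

**Further compounds**

F1 | step 13 | (2E,8E)-4,4,8,10-tetramethyl-9-[(3R)-3-methyl-3-(triethylsilyloxy)pent-4-en-1-yl]-5-oxoundeca-2,8,10-trienoic acid | OC(=O)/C=C/C(C)(C)C(=O)CC/C(C)=C(/C(C)=C)CC[C@@](C)(O[Si](CC)(CC)CC)C=C
F2 | step 13 | (4R)-4-benzyl-3-acyloxazolidin-2-one of F1 (trienimide) | O=C(/C=C/C(C)(C)C(=O)CC/C(C)=C(/C(C)=C)CC[C@@](C)(O[Si](CC)(CC)CC)C=C)N1[C@H](Cc2ccccc2)COC1=O
F3 | step 13 | (4R)-4-benzyl-3-acyloxazolidin-2-one of acid 25 (cycloadduct imide) | C=C[C@](C)(O[Si](CC)(CC)CC)CCC1=C(C)C[C@@H](C(=O)N3[C@H](Cc4ccccc4)COC3=O)[C@@H]2C(C)(C)C(=O)CC[C@@]12C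
F4 | step 5 | (3R)-3-methyl-3-(triethylsilyloxy)hept-1-en-6-yne | C#CCC[C@@](C)(O[Si](CC)(CC)CC)C=C
F5 | step 5 | methyl (6R)-6-methyl-6-(triethylsilyloxy)oct-7-en-2-ynoate | COC(=O)C#CCC[C@@](C)(O[Si](CC)(CC)CC)C=C
F6 | step 17 | (3S,5S,10R,13R)-13-(triethylsilyloxy)labda-8(9),14-dien-3-yl trifluoromethanesulfonate | C=C[C@](C)(O[Si](CC)(CC)CC)CCC1=C(C)CC[C@@H]2C(C)(C)[C@@H](OS(=O)(=O)C(F)(F)F)CC[C@@]12C
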